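## Retrosynthetic overview

- Feature: C1 of ring B is doubly benzylic (bonded to C8a of ring A and to the pendant aryl) and para to the free OH of the 4-hydroxy-3,5-dimethoxyphenyl ring. A C1 carbinol of either configuration therefore gives one planar p-quinone methide, and the neighbouring C2 can attack it as an enamine once its CH2OH carbon is an aldehyde.
- Target 23 ⇐ debenzylation and C=O reduction ⇐ tetralin aldehyde 21 ⇐ C1–C2 disconnection (enamine 1,6-addition, closes ring B) ⇐ open-chain (R)-aldehyde 19 with a p-hydroxybenzhydrol on ring A.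
- 19 ⇐ C1–C8a disconnection: aryllithium from bromide 13 plus silylated syringaldehyde 14, then alkene cleavage and desilylation.
- 13 ⇐ C3–C4 disconnection: oxazolidinone-directed alkylation of pentenoyl imide 9 with benzyl bromide 5 (from syringaldehyde), which sets C3.
- Ring order: ring A and the pendant ring come intact from syringaldehyde; ring B is the only ring made (step 13).

Key step: step 13

Assumption: tetralin numbering is used (C1 bears the pendant aryl, C2 and C3 the CH2OH groups, C4 is the CH2, C4a–C8a are ring A). Benzhydrols 16–19 are carried as mixtures of C1 epimers, because step 13 erases this centre.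

## Route

Step 1
Reactants: 1 syringaldehyde
Product: 2 4-(benzyloxy)-3,5-dimethoxybenzaldehyde
Conditions: BnBr, K2CO3, DMF, 60 °C
Reagents that add atoms: benzyl bromide, BrCc1ccccc1
Why: Williamson ether synthesis, in which the phenoxide formed by K2CO3 displaces bromide from benzyl bromide (SN2) and the aldehyde is not touched.

Step 2
Reactants: 2 4-(benzyloxy)-3,5-dimethoxybenzaldehyde
Product: 3 4-(benzyloxy)-2-bromo-3,5-dimethoxybenzaldehyde
Conditions: NBS, MeCN, 0 °C to rt, dark
Reagents that add atoms: N-bromosuccinimide, O=C1CCC(=O)N1Br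
Why: Electrophilic aromatic bromination, in which the two open ring positions are equivalent and each lies ortho and para to a methoxy group, so a single monobromide should form while the aldehyde and the new halogen slow a second bromination.

Step 3
Reactants: 3 4-(benzyloxy)-2-bromo-3,5-dimethoxybenzaldehyde
Product: 4 [4-(benzyloxy)-2-bromo-3,5-dimethoxyphenyl]methanol
Conditions: NaBH4, MeOH/THF, 0 °C
Reagents that add atoms: none
Why: NaBH4 reduction of the aldehyde to the benzylic alcohol, which leaves the aryl bromide and the benzyl ether alone.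

Step 4
Reactants: 4 [4-(benzyloxy)-2-bromo-3,5-dimethoxyphenyl]methanol
Product: 5 4-(benzyloxy)-2-bromo-3,5-dimethoxybenzyl bromide
Conditions: PBr3, CH2Cl2, 0 °C
Reagents that add atoms: phosphorus tribromide, BrP(Br)Br
Why: Bromination of a primary benzylic alcohol through its phosphite ester (SN2 by bromide), fast at 0 °C so that the aryl benzyl ether should survive.

Step 5
Reactants: 6 4-pentenoic acid; 7 (R)-4-benzyl-2-oxazolidinone
Product: 9 (R)-4-benzyl-3-(pent-4-enoyl)oxazolidin-2-one, via mixed pivalic anhydride 8 (not isolated)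
Conditions: t-BuCOCl, Et3N, THF, −20 °C; then LiCl, 7, −20 °C to rt
Reagents that add atoms: none
Why: N-acylation of the oxazolidinone by the mixed anhydride under LiCl/Et3N activation, the nitrogen attacking the less hindered pentenoyl carbonyl.

Step 6
Reactants: 9 (R)-4-benzyl-3-(pent-4-enoyl)oxazolidin-2-one; 5 4-(benzyloxy)-2-bromo-3,5-dimethoxybenzyl bromide
Product: 11 (R)-4-benzyl-3-[(S)-2-{[4-(benzyloxy)-2-bromo-3,5-dimethoxyphenyl]methyl}pent-4-enoyl]oxazolidin-2-one, via sodium Z-enolate 10 (not isolated)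
Conditions: NaN(SiMe3)2, THF, −78 °C; then 5, −78 to −30 °C
Reagents that add atoms: none
Why: Evans asymmetric alkylation, in which the chelated sodium Z-enolate is shielded on one face by the benzyl group of the (R)-auxiliary, so the benzylic bromide enters from the other face and sets the (S) α-centre, the future C3.

Step 7
Reactants: 11 alkylated imide
Product: 12 (S)-2-{[4-(benzyloxy)-2-bromo-3,5-dimethoxyphenyl]methyl}pent-4-en-1-ol
Conditions: LiBH4, MeOH (1 equiv), THF, 0 °C
Reagents that add atoms: none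
Why: Reductive removal of the auxiliary (hydride attack at the exocyclic imide carbonyl) gives the primary alcohol without epimerisation, and the aryl bromide and alkene are inert.

Step 8
Reactants: 12 (S)-2-{[4-(benzyloxy)-2-bromo-3,5-dimethoxyphenyl]methyl}pent-4-en-1-ol
Product: 13 2-(benzyloxy)-5-{(S)-2-[(benzyloxy)methyl]pent-4-en-1-yl}-4-bromo-1,3-dimethoxybenzene
Conditions: NaH, BnBr, Bu4NI (cat.), THF/DMF, 0 °C to rt
Reagents that add atoms: benzyl bromide, BrCc1ccccc1
Why: Williamson benzylation of the sodium alkoxide (SN2), which masks the future C3 CH2OH so that it cannot later capture the quinone methide or the aldehyde.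

Step 9
Reactants: 1 syringaldehyde
Product: 14 4-[(tert-butyldimethylsilyl)oxy]-3,5-dimethoxybenzaldehyde
Conditions: TBSCl, imidazole, DMF, rt
Reagents that add atoms: tert-butyldimethylsilyl chloride, CC(C)(C)[Si](C)(C)Cl
Why: Silylation of the phenol with imidazole as base and nucleophilic catalyst, giving an aryl silyl ether that tolerates organolithium addition and periodate.

Step 10
Reactants: 13 aryl bromide; 14 4-[(tert-butyldimethylsilyl)oxy]-3,5-dimethoxybenzaldehyde
Product: 16 {3-(benzyloxy)-6-[(S)-2-(benzyloxymethyl)pent-4-en-1-yl]-2,4-dimethoxyphenyl}{4-[(tert-butyldimethylsilyl)oxy]-3,5-dimethoxyphenyl}methanol (both carbinol epimers), via aryllithium 15 (not isolated)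
Conditions: n-BuLi, THF, −78 °C; then 14, −78 to −40 °C; NH4Cl aq.
Reagents that add atoms: none
Why: Bromine–lithium exchange is faster than any deprotonation at −78 °C and the aryllithium adds 1,2 to the non-enolisable aldehyde, forming the C1–C8a bond; the new carbinol centre forms without control, which is harmless because step 13 erases it.

Step 11
Reactants: 16 benzhydrol with terminal alkene
Product: 18 (R)-3-[(benzyloxy)methyl]-4-[4-(benzyloxy)-2-({4-[(tert-butyldimethylsilyl)oxy]-3,5-dimethoxyphenyl}(hydroxy)methyl)-3,5-dimethoxyphenyl]butanal (carbinol epimers), via vicinal diol 17 (not isolated)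
Conditions: OsO4 (2 mol %), NaIO4, 2,6-lutidine, dioxane/H2O, rt
Reagents that add atoms: osmium tetroxide, O=[Os](=O)(=O)=O (delivers the oxygen); sodium periodate, [Na+].[O-]I(=O)(=O)=O (terminal oxygen source)
Why: Lemieux–Johnson oxidation, in which OsO4-catalysed dihydroxylation of the only alkene and periodate glycol cleavage give the aldehyde, C3 (β to the carbonyl) cannot epimerise, and the silyl ether keeps the electron-rich phenol away from periodate.

Step 12
Reactants: 18 silylated aldehyde
Product: 19 (R)-3-[(benzyloxy)methyl]-4-{4-(benzyloxy)-2-[hydroxy(4-hydroxy-3,5-dimethoxyphenyl)methyl]-3,5-dimethoxyphenyl}butanal (carbinol epimers)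
Conditions: Bu4NF, AcOH (1:1), THF, 0 °C
Reagents that add atoms: none
Why: Fluoride cleaves the aryl O–Si bond, and the acetic acid buffer keeps the phenol protonated so that neither base-induced loss of hydroxide from the carbinol nor aldol reaction of the aldehyde should set in.

Step 13
Reactants: 19 p-hydroxybenzhydrol aldehyde (both C1 epimers)
Product: 21 (1S,2R,3R)-7-(benzyloxy)-3-[(benzyloxy)methyl]-1-(4-hydroxy-3,5-dimethoxyphenyl)-6,8-dimethoxy-1,2,3,4-tetrahydronaphthalene-2-carbaldehyde, via quinone methide enamine 20 (not isolated)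
Conditions: pyrrolidine (20 mol %), CF3CO2H (30 mol %), CH2Cl2 (0.02 M), 0 °C to rt
Reagents that add atoms: none
Why: The slight excess of acid ionises the doubly benzylic carbinol of either epimer and loss of the phenolic proton gives one planar p-quinone methide, while pyrrolidine condenses with the aldehyde to the E-enamine, so that 20 carries both reactive ends. The closest known reaction type is the amine-catalysed α-alkylation of aldehydes by 1,6-addition of their enamines to p-quinone methides, including quinone methides released in situ from p-hydroxybenzhydrols; it is used here in an intramolecular sense. Ring B closes in a 6-(enolexo)-exo-trig mode when the enamine α-carbon (C2) bonds to the exocyclic C1, the pendant ring regains its aromaticity, and hydrolysis of the iminium ion returns the aldehyde and the amine. C1 is controlled by the fixed C3 centre through a half-chair transition state in which CH2OBn at C3 and the dienone ring at C1 are both pseudo-equatorial (1,3-cis). C2 is set trans to both neighbours in the same transition state and, being the α-carbon of the product aldehyde, can still equilibrate through the enamine to the all-equatorial arrangement. The step needs C-alkylation within the molecule to outrun intermolecular capture of the quinone methide and needs attack on the 1,3-cis face; the six-membered tether, high dilution, the benzyl ethers on the C3 CH2OH and the ring A phenol, and C2 being the only enolisable carbon secure the first, and the equatorial preference of the C3 substituent the second.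

Step 14
Reactants: 21 tetralin aldehyde
Product: 22 {(1S,2R,3R)-7-(benzyloxy)-3-[(benzyloxy)methyl]-1-(4-hydroxy-3,5-dimethoxyphenyl)-6,8-dimethoxy-1,2,3,4-tetrahydronaphthalen-2-yl}methanol
Conditions: NaBH4, MeOH, 0 °C
Reagents that add atoms: none
Why: NaBH4 reduction of the aldehyde to the primary alcohol, run at 0 °C directly after step 13 so that C2 keeps its configuration.

Step 15
Reactants: 22 dibenzyl ether
Product: 23 [(1S,2R,3R)-7-hydroxy-1-(4-hydroxy-3,5-dimethoxyphenyl)-6,8-dimethoxy-1,2,3,4-tetrahydronaphthalene-2,3-diyl]dimethanol (target)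
Conditions: H2 (1 atm), 10% Pd/C, MeOH/EtOAc, rt
Reagents that add atoms: none
Why: Catalytic hydrogenolysis of the aryl and the alkyl benzyl ether; the bonds from C1 to both rings are C–C bonds and are not cleaved, and no stereocentre is touched.

## Compound list

1 | syringaldehyde | COc1cc(C=O)cc(OC)c1O | starting material
2 | 4-(benzyloxy)-3,5-dimethoxybenzaldehyde | COc1cc(C=O)cc(OC)c1OCc1ccccc1 | intermediate
3 | 4-(benzyloxy)-2-bromo-3,5-dimethoxybenzaldehyde | COc1cc(C=O)c(Br)c(OC)c1OCc1ccccc1 | intermediate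
4 | [4-(benzyloxy)-2-bromo-3,5-dimethoxyphenyl]methanol | COc1cc(CO)c(Br)c(OC)c1OCc1ccccc1 | intermediate
5 | 4-(benzyloxy)-2-bromo-3,5-dimethoxybenzyl bromide | COc1cc(CBr)c(Br)c(OC)c1OCc1ccccc1 | intermediate
6 | 4-pentenoic acid | C=CCCC(=O)O | starting material
7 | (R)-4-benzyl-2-oxazolidinone | O=C1N[C@H](Cc2ccccc2)CO1 | starting material
8 | 4-pentenoic pivalic anhydride | C=CCCC(=O)OC(=O)C(C)(C)C | intermediate
9 | (R)-4-benzyl-3-(pent-4-enoyl)oxazolidin-2-one | C=CCCC(=O)N1[C@H](Cc2ccccc2)COC1=O | intermediate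
10 | sodium Z-enolate of 9 | C=CC/C=C(\[O-])N1[C@H](Cc2ccccc2)COC1=O.[Na+] | intermediate
11 | (R)-4-benzyl-3-[(S)-2-{[4-(benzyloxy)-2-bromo-3,5-dimethoxyphenyl]methyl}pent-4-enoyl]oxazolidin-2-one | C=CC[C@@H](Cc1cc(OC)c(OCc2ccccc2)c(OC)c1Br)C(=O)N1[C@H](Cc2ccccc2)COC1=O | intermediate
12 | (S)-2-{[4-(benzyloxy)-2-bromo-3,5-dimethoxyphenyl]methyl}pent-4-en-1-ol | C=CC[C@@H](Cc1cc(OC)c(OCc2ccccc2)c(OC)c1Br)CO | intermediate
13 | 2-(benzyloxy)-5-{(S)-2-[(benzyloxy)methyl]pent-4-en-1-yl}-4-bromo-1,3-dimethoxybenzene | C=CC[C@@H](Cc1cc(OC)c(OCc2ccccc2)c(OC)c1Br)COCc1ccccc1 | intermediate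
14 | 4-[(tert-butyldimethylsilyl)oxy]-3,5-dimethoxybenzaldehyde | COc1cc(C=O)cc(OC)c1O[Si](C)(C)C(C)(C)C | intermediate
15 | aryllithium from 13 (Li in place of Br) | C=CC[C@@H](Cc1cc(OC)c(OCc2ccccc2)c(OC)c1[Li])COCc1ccccc1 | intermediate
16 | {3-(benzyloxy)-6-[(S)-2-(benzyloxymethyl)pent-4-en-1-yl]-2,4-dimethoxyphenyl}{4-[(tert-butyldimethylsilyl)oxy]-3,5-dimethoxyphenyl}methanol, both carbinol epimers | C=CC[C@@H](Cc1cc(OC)c(OCc2ccccc2)c(OC)c1C(O)c1cc(OC)c(O[Si](C)(C)C(C)(C)C)c(OC)c1)COCc1ccccc1 | intermediate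
17 | 1,2-diol from dihydroxylation of the alkene of 16, diol and carbinol epimers | OCC(O)C[C@@H](Cc1cc(OC)c(OCc2ccccc2)c(OC)c1C(O)c1cc(OC)c(O[Si](C)(C)C(C)(C)C)c(OC)c1)COCc1ccccc1 | intermediate
18 | (R)-3-[(benzyloxy)methyl]-4-[4-(benzyloxy)-2-({4-[(tert-butyldimethylsilyl)oxy]-3,5-dimethoxyphenyl}(hydroxy)methyl)-3,5-dimethoxyphenyl]butanal, carbinol epimers | O=CC[C@@H](Cc1cc(OC)c(OCc2ccccc2)c(OC)c1C(O)c1cc(OC)c(O[Si](C)(C)C(C)(C)C)c(OC)c1)COCc1ccccc1 | intermediate
19 | (R)-3-[(benzyloxy)methyl]-4-{4-(benzyloxy)-2-[hydroxy(4-hydroxy-3,5-dimethoxyphenyl)methyl]-3,5-dimethoxyphenyl}butanal, carbinol epimers | COc1cc(C(O)c2c(C[C@@H](COCc3ccccc3)CC=O)cc(OC)c(OCc3ccccc3)c2OC)cc(OC)c1O | intermediate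
20 | p-quinone methide of 19 (2,6-dimethoxy-4-arylmethylidene-cyclohexa-2,5-dienone) with the aldehyde as its pyrrolidine E-enamine | COC1=CC(=Cc2c(C[C@@H](COCc3ccccc3)/C=C/N3CCCC3)cc(OC)c(OCc3ccccc3)c2OC)C=C(OC)C1=O | intermediate
21 | (1S,2R,3R)-7-(benzyloxy)-3-[(benzyloxy)methyl]-1-(4-hydroxy-3,5-dimethoxyphenyl)-6,8-dimethoxy-1,2,3,4-tetrahydronaphthalene-2-carbaldehyde | COc1cc([C@H]2c3c(cc(OC)c(OCc4ccccc4)c3OC)C[C@@H](COCc3ccccc3)[C@@H]2C=O)cc(OC)c1O | intermediate
22 | {(1S,2R,3R)-7-(benzyloxy)-3-[(benzyloxy)methyl]-1-(4-hydroxy-3,5-dimethoxyphenyl)-6,8-dimethoxy-1,2,3,4-tetrahydronaphthalen-2-yl}methanol | COc1cc([C@H]2c3c(cc(OC)c(OCc4ccccc4)c3OC)C[C@@H](COCc3ccccc3)[C@@H]2CO)cc(OC)c1O | intermediate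
23 | [(1S,2R,3R)-7-hydroxy-1-(4-hydroxy-3,5-dimethoxyphenyl)-6,8-dimethoxy-1,2,3,4-tetrahydronaphthalene-2,3-diyl]dimethanol | COc1cc([C@H]2c3c(cc(OC)c(O)c3OC)C[C@@H](CO)[C@@H]2CO)cc(OC)c1O | target

## Step count and risks

Total steps: 15. Longest linear sequence: 13 steps (1, 2, 3, 4, 6, 7, 8, 10, 11, 12, 13, 14, 15, from syringaldehyde).

**Step 13 (ring closure).** The enamine may add to the wrong face of the quinone methide: the methoxy group at C8 presses on a pseudo-equatorial dienone ring, which could tip closure toward the 1,3-trans series. Intermolecular capture of the quinone methide by phenol or amine may also outrun ring closure.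

The fallback sets out from alcohol 12 and returns at target 23. It closes ring B through the C1–C8a bond by a Friedel–Crafts reaction, in which C1 is controlled by the adjacent C2 centre.
- OsO4/NaIO4/2,6-lutidine cleaves the alkene of 12, and the hydroxy aldehyde closes to the lactol (4R)-4-{[4-(benzyloxy)-2-bromo-3,5-dimethoxyphenyl]methyl}tetrahydrofuran-2-ol F1.
- TEMPO/PhI(OAc)2 oxidises it to the lactone (R)-4-{[4-(benzyloxy)-2-bromo-3,5-dimethoxyphenyl]methyl}dihydrofuran-2(3H)-one F2.
- Its lithium enolate (LiN(SiMe3)2, THF, −78 °C) should add to aldehyde 2 anti to the benzylic substituent, giving the trans aldol (3S,4R)-3-{[4-(benzyloxy)-3,5-dimethoxyphenyl](hydroxy)methyl}-4-{[4-(benzyloxy)-2-bromo-3,5-dimethoxyphenyl]methyl}dihydrofuran-2(3H)-one F3 (carbinol epimers).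
- CF3CO2H in CH2Cl2 ionises the carbinol. The one free position of ring A (bromine blocks the other and ends at C5) should attack the cation trans to the lactone carbon on C2, giving the all-trans 5-bromo-1-aryltetralin 2,3-fused γ-lactone F4.
- LiAlH4 (THF, 0 °C) opens it to the 5-bromo diol F5.
- H2, Pd/C, Et3N in MeOH removes both aryl benzyl ethers and the bromine and delivers 23.

**Step 10 (aryllithium addition).** The hindered, doubly ortho-substituted aryllithium may be protonated before it adds, or may add slowly to the electron-rich aldehyde, so that debrominated arene accumulates.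

The fallback sets out from bromide 13 and returns at 16, with the roles of the two rings reversed.
- Bromine–lithium exchange as before and quench with the small electrophile DMF gives 3-(benzyloxy)-6-{(S)-2-[(benzyloxy)methyl]pent-4-en-1-yl}-2,4-dimethoxybenzaldehyde F6.
- Commercial 4-bromo-2,6-dimethoxyphenol is silylated (TBSCl, imidazole) to (4-bromo-2,6-dimethoxyphenoxy)(tert-butyl)dimethylsilane F7.
- Mg in THF converts F7 into the unhindered Grignard reagent {4-[(tert-butyldimethylsilyl)oxy]-3,5-dimethoxyphenyl}magnesium bromide F8, which adds to F6 to give 16.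

**Step 12 (desilylation).** Unmasking the phenol next to the carbinol and the aldehyde may trigger premature loss of hydroxide (uncontrolled quinone methide formation and oligomerisation) or aldol condensation.

The fallback sets out from 18 and returns at 21; ring closure precedes desilylation.
- Pyrrolidine/CF3CO2H in CH2Cl2 ionises the silylated benzhydrol to its stabilised diarylmethyl cation, which the enamine captures (amine-catalysed SN1-type α-alkylation of an aldehyde with a benzhydrol). This should give the silylated tetralin aldehyde (1S,2R,3R)-7-(benzyloxy)-3-[(benzyloxy)methyl]-1-{4-[(tert-butyldimethylsilyl)oxy]-3,5-dimethoxyphenyl}-6,8-dimethoxy-1,2,3,4-tetrahydronaphthalene-2-carbaldehyde F9.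
- Bu4NF/AcOH then frees the phenol of this sturdier compound to give 21.

## Further compounds

F1 | step 13 | (4R)-4-{[4-(benzyloxy)-2-bromo-3,5-dimethoxyphenyl]methyl}tetrahydrofuran-2-ol (anomers) | OC1C[C@@H](Cc2cc(OC)c(OCc3ccccc3)c(OC)c2Br)CO1
F2 | step 13 | (R)-4-{[4-(benzyloxy)-2-bromo-3,5-dimethoxyphenyl]methyl}dihydrofuran-2(3H)-one | O=C1C[C@@H](Cc2cc(OC)c(OCc3ccccc3)c(OC)c2Br)CO1
F3 | step 13 | (3S,4R)-3-{[4-(benzyloxy)-3,5-dimethoxyphenyl](hydroxy)methyl}-4-{[4-(benzyloxy)-2-bromo-3,5-dimethoxyphenyl]methyl}dihydrofuran-2(3H)-one, carbinol epimers | O=C1[C@H](C(O)c2cc(OC)c(OCc3ccccc3)c(OC)c2)[C@@H](Cc2cc(OC)c(OCc3ccccc3)c(OC)c2Br)CO1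
F4 | step 13 | all-trans 7-(benzyloxy)-1-[4-(benzyloxy)-3,5-dimethoxyphenyl]-5-bromo-6,8-dimethoxytetralin with a γ-lactone fused at C2–C3 (carbonyl on C2) | COc1cc([C@H]2c3c(c(Br)c(OC)c(OCc4ccccc4)c3OC)C[C@H]3COC(=O)[C@H]23)cc(OC)c1OCc1ccccc1
F5 | step 13 | [(1S,2R,3R)-7-(benzyloxy)-1-[4-(benzyloxy)-3,5-dimethoxyphenyl]-5-bromo-6,8-dimethoxy-1,2,3,4-tetrahydronaphthalene-2,3-diyl]dimethanol | COc1cc([C@H]2c3c(c(Br)c(OC)c(OCc4ccccc4)c3OC)C[C@@H](CO)[C@@H]2CO)cc(OC)c1OCc1ccccc1
F6 | step 10 | 3-(benzyloxy)-6-{(S)-2-[(benzyloxy)methyl]pent-4-en-1-yl}-2,4-dimethoxybenzaldehyde | C=CC[C@@H](Cc1cc(OC)c(OCc2ccccc2)c(OC)c1C=O)COCc1ccccc1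
F7 | step 10 | (4-bromo-2,6-dimethoxyphenoxy)(tert-butyl)dimethylsilane | COc1cc(Br)cc(OC)c1O[Si](C)(C)C(C)(C)C
F8 | step 10 | {4-[(tert-butyldimethylsilyl)oxy]-3,5-dimethoxyphenyl}magnesium bromide | COc1cc([Mg]Br)cc(OC)c1O[Si](C)(C)C(C)(C)C
F9 | step 12 | (1S,2R,3R)-7-(benzyloxy)-3-[(benzyloxy)methyl]-1-{4-[(tert-butyldimethylsilyl)oxy]-3,5-dimethoxyphenyl}-6,8-dimethoxy-1,2,3,4-tetrahydronaphthalene-2-carbaldehyde | COc1cc([C@H]2c3c(cc(OC)c(OCc4ccccc4)c3OC)C[C@@H](COCc3ccccc3)[C@@H]2C=O)cc(OC)c1O[Si](C)(C)C(C)(C)C
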